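Raise the temperature from −5 °C through 10 °C to 25 °C, hold each flask for the same 12 min, and ask what becomes of the target.

all flasks: starting material 0.50 M; reagent 0.450 M; second substrate 2.50 M; protic impurity 0.0500 M; time 12 min

| run | temperature |
|---|---|
| teal | −5 °C |
| ochre | 10 °C |
| grey | 25 °C |

    starting material + reagent → target (k1 = 0.0039 /M/s, Ea1 = 63.0 kJ/mol)
    second substrate + reagent → second product (k2 = 6.9 × 10⁻⁴ /M/s, Ea2 = 59.0 kJ/mol)
    starting material + protic impurity → quenched substrate (k3 = 0.017 /M/s, Ea3 = 65.0 kJ/mol)
    target → over-reaction product (k4 = 0.0047 /s, Ea4 = 75.0 kJ/mol)
    (constants at 25 °C)

1. which flask leads in amount of target, in percent of the starting material charged ("all alike" within 1.5 percentage points) (teal / ochre / grey / all alike)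
2. how much target is there at the end, in percent of the starting material charged: teal
3. how much target is there at the end, in percent of the starting material charged: ochre
4. how much target is there at the end, in percent of the starting material charged: grey

- the list of constants is for 25 °C, to be carried to other temperatures by the activation energies

**Bench rule.** Take the target's share of the charge as the making constant times c(reagent) times the time, a rule that serves while the target survives and the reagent stays. For teal, carry the constants down with the given speed-up of the third step from teal to grey, 19, raised to the ratio of activation energies. The rule then gives 7.36%, and the loss constant times the time is 0.115, which is less than one, so keep this figure for teal as an overestimate, for the rule counts no loss of target and no fall of c(reagent) or of the starting material.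

**Its border.** Apply the same rule to grey and it prints 126% of the charge, which cannot stand. The loss constant times the time is 3.36 in grey, which is more than one, so the target there lives for less than the run, and the rule, which counts no loss, cannot serve in grey.

**Tail ratio.** Ask instead what grey must end in. At the start, the second substrate uses 0.88 of reagent for each unit the starting material uses, and the protic impurity claims its 0.0500 M, so expect 42.2% of the starting material to remain. The reagent then falls in a pseudo-first-order way with constant 0.153 /min, slower than the target's loss at 0.28 /min, so the target follows the reagent down instead of falling at its own pace. Its share of the charge is then c(reagent) times the share of starting material left times the making constant over the difference of those two constants, and call that last factor the tail ratio 1.81 /M. With c(reagent) reckoned at 0.0718 M, grey should hold 5.50%. Ochre lies between the two limits, and I expect it to lead.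

**The forecast.** It names ochre, with 6.1% for teal, 13.6% for ochre and 5% for grey, on the ground that “warming favours loss of the target”. My figures for teal and grey are higher.

**Grey read.** The run puts ochre ahead at 14.0%, more than teal's 6.09% and grey's 5.17%. Grey's readings, 12% of the reagent and 54% of the starting material left, put through the tail ratio give 5.36%. Now read grey later, at 50 min: with 0.038% of the reagent and 49% of the starting material left, the ratio gives 0.0153%, and that reading of grey holds 0.0151% of target.

(Its constants were set for the occasion; no experiment stands behind them.)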